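**Plan**

- Ring numbering of the target: O1, C2 (aryl), C3 (CH2OH), C4 (arylmethyl), C5 (CH2). The retrosynthesis cuts O1–C2 first, then C2–C3 and C4–CH2Ar.
- Enabling feature: C3–C4 lies between C5 and the hydroxymethyl carbon. With C5 written as a lactone carbonyl and the hydroxymethyl carbon as a menthyl acetal, C3=C4 is the alkene of a butenolide, C2 a dithiane-masked aroyl anion and the C4 side chain a benzylic bromide.
- Forward: O-benzylsyringaldehyde gives both the dithiane and the bromide, and furfural plus (−)-menthol give the (5R)-menthyloxybutenolide. The three are joined in one flask (C2–C3, then C4–CH2Ar). The tetrahydrofuran is the only ring built and closes last (O1–C2), after unmasking and hydride reduction.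
- Stereochemistry: the crystallised menthyl acetal centre sends the dithiane anti (sets C3), and the dithianyl group sends the bromide anti (sets C4). The trans lactone becomes the 3,4-cis ether because C5, not the acetal carbon, joins O1. C2 is set by a stereoconvergent SN1 closure, trans to C3.
- Both phenols stay benzyl-protected until the last step.

Key step: step 7

Remark: lignan labels map as C7 = ring C2, C8 = ring C3, C9 = the CH2OH carbon, C8' = ring C4, C9' = ring C5, C7' = the arylmethyl CH2. The carbinol centre of 16 is carried as an epimer mixture because it is ionised in step 10.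

Step 1
Reactants: 1 syringaldehyde
Product: 2 4-(benzyloxy)-3,5-dimethoxybenzaldehyde
Conditions: BnBr, K2CO3, DMF, 60 °C
Reagents that add atoms: benzyl bromide, BrCc1ccccc1
Why: Williamson etherification of the acidic 2,6-dimethoxyphenol with a reactive benzylic halide should be clean, and the benzyl ether is inert to the organolithium, hydride and acid steps that follow.

Step 2
Reactants: 2 4-(benzyloxy)-3,5-dimethoxybenzaldehyde; 3 propane-1,3-dithiol
Product: 4 2-[4-(benzyloxy)-3,5-dimethoxyphenyl]-1,3-dithiane
Conditions: BF3·OEt2 (cat.), CH2Cl2, 0 °C → rt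
Reagents that add atoms: none
Why: Lewis-acid-catalysed dithioacetalisation of an aromatic aldehyde is routine and turns the future ring C2 into a carbon that can be deprotonated.

Step 3
Reactants: 2 4-(benzyloxy)-3,5-dimethoxybenzaldehyde
Product: 5 [4-(benzyloxy)-3,5-dimethoxyphenyl]methanol
Conditions: NaBH4, MeOH, 0 °C
Reagents that add atoms: none
Why: Chemoselective borohydride reduction of an aryl aldehyde to the benzylic alcohol.

Step 4
Reactants: 5 [4-(benzyloxy)-3,5-dimethoxyphenyl]methanol
Product: 6 2-(benzyloxy)-5-(bromomethyl)-1,3-dimethoxybenzene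
Conditions: PBr3, CH2Cl2, 0 °C; used directly
Reagents that add atoms: phosphorus tribromide, BrP(Br)Br
Why: Bromination of an electron-rich benzylic alcohol with PBr3 through the phosphite ester should be fast at 0 °C, and the labile bromide is used without storage.

Step 5
Reactants: 7 furfural
Product: 8 5-hydroxyfuran-2(5H)-one (racemic)
Conditions: O2, hν (visible), methylene blue (C16H18ClN3S, cat.), MeOH, rt
Reagents that add atoms: dioxygen, O=O
Why: Dye-sensitised singlet-oxygen [4+2] cycloaddition to the furan gives an endoperoxide that fragments in methanol with loss of the formyl carbon as methyl formate, leaving the hydroxybutenolide, whose C5 centre is re-set in step 6.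

Step 6
Reactants: 8 5-hydroxyfuran-2(5H)-one; 9 (1R,2S,5R)-(−)-menthol
Product: 11 (5R)-5-{[(1R,2S,5R)-2-isopropyl-5-methylcyclohexyl]oxy}furan-2(5H)-one, via C5-epimeric menthyl acetal mixture 10 (not isolated)
Conditions: p-TsOH·H2O (cat.), toluene, reflux, azeotropic removal of H2O; crystallisation from hexane, mother liquor re-equilibrated with acid
Reagents that add atoms: none
Why: Acid-catalysed acetalisation gives both C5 epimers, which interconvert through the ring oxocarbenium ion, and the (5R) epimer should be drawn out by crystallisation, so C5 is set by crystallisation-driven epimer selection against the fixed menthol centres.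

Step 7
Reactants: 4 2-[4-(benzyloxy)-3,5-dimethoxyphenyl]-1,3-dithiane; 11 (5R)-5-{[(1R,2S,5R)-2-isopropyl-5-methylcyclohexyl]oxy}furan-2(5H)-one; 6 2-(benzyloxy)-5-(bromomethyl)-1,3-dimethoxybenzene
Product: 14 (3R,4R,5R)-3-[4-(benzyloxy)-3,5-dimethoxybenzyl]-4-{2-[4-(benzyloxy)-3,5-dimethoxyphenyl]-1,3-dithian-2-yl}-5-{[(1R,2S,5R)-2-isopropyl-5-methylcyclohexyl]oxy}dihydrofuran-2(3H)-one, via 2-lithio-2-aryl-1,3-dithiane 12 (not isolated), via lithium lactone enolate 13 (not isolated)
Conditions: 4, n-BuLi, THF, −78 → −20 °C; 11, −78 °C; 6, DMPU, −78 °C → rt; aq. NH4Cl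
Reagents that add atoms: none
Why: n-BuLi removes the doubly sulfur-stabilised benzylic proton of 4 to give the acyl-anion equivalent 12, which adds in Michael fashion to the β-carbon of butenolide 11 to form lithium enolate 13, and 13 is then C-alkylated (SN2) by benzylic bromide 6. The closest known reaction type is the one-pot conjugate addition–enolate alkylation of lithiated 2-aryl-1,3-dithianes on 5-alkoxybutenolides with benzylic halides. No ring is closed; the two new bonds are C7–C8 (ring C2–C3 of the target) and C8'–C7' (ring C4–CH2Ar). The new centre at lactone C4 is controlled by the menthyloxy group on C5, which shields its own face of the flat butenolide so that 12 enters anti and gives the 4,5-trans adduct. The new centre at lactone C3 is controlled by the bulky aryldithianyl group just placed on C4, which sends the bromide to the opposite face of the enolate and gives the 3,4-trans lactone. The step needs 1,4- over 1,2-addition, which the soft, hindered, charge-delocalised dithianyl anion in THF at −78 °C should secure, and it needs 12 to be consumed before 6 is added, which the fast irreversible addition to the doubly activated acceptor should secure.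

Step 8
Reactants: 14 the dithianyl lactone from step 7
Product: 15 (3R,4R,5R)-4-[4-(benzyloxy)-3,5-dimethoxybenzoyl]-3-[4-(benzyloxy)-3,5-dimethoxybenzyl]-5-{[(1R,2S,5R)-2-isopropyl-5-methylcyclohexyl]oxy}dihydrofuran-2(3H)-one
Conditions: PhI(OCOCF3)2, MeCN–H2O (9:1), 0 °C → rt, short reaction time
Reagents that add atoms: water, O
Why: Oxidative dithioacetal hydrolysis with a hypervalent iodine reagent (S-activation, thionium ion, capture by water) is fast under nearly neutral conditions that should leave the menthyl acetal, lactone and benzyl ethers untouched, and the centre next to the new ketone already holds the favoured all-trans arrangement.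

Step 9
Reactants: 15 the aroyl lactone from step 8
Product: 16 (2R,3R)-2-[4-(benzyloxy)-3,5-dimethoxybenzyl]-3-{[4-(benzyloxy)-3,5-dimethoxyphenyl](hydroxy)methyl}butane-1,4-diol (mixture of carbinol epimers)
Conditions: LiAlH4, THF, 0 °C → rt; H2O, aq. NaOH work-up
Reagents that add atoms: none
Why: Exhaustive LiAlH4 reduction converts the ketone to the carbinol (either epimer serves), the lactone carbonyl to CH2OH and, after collapse of the freed hemiacetal with loss of menthoxide, the former acetal carbon to CH2OH, without touching the two C–H stereocentres.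

Step 10
Reactants: 16 the triol from step 9
Product: 17 {(2S,3R,4R)-2-[4-(benzyloxy)-3,5-dimethoxyphenyl]-4-[4-(benzyloxy)-3,5-dimethoxybenzyl]tetrahydrofuran-3-yl}methanol
Conditions: (+)-10-camphorsulfonic acid (cat.), CH2Cl2, 0 °C → rt
Reagents that add atoms: none
Why: Acid-catalysed SN1 cycloetherification in which either carbinol epimer ionises to the same alkoxy-stabilised benzylic cation, the C9' hydroxyl captures it in a five-membered closure (the C9 hydroxyl could only form an oxetane), and because the benzylic ether can re-ionise the aryl group should settle on the face opposite the C3 hydroxymethyl and C4 arylmethyl groups, giving the (2S) centre.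

Step 11
Reactants: 17 the dibenzyl ether from step 10
Product: 18 (+)-(7S,8R,8'R)-5,5'-dimethoxylariciresinol
Conditions: H2 (1 atm), 10% Pd/C, EtOAc, rt, stopped after two equivalents of H2
Reagents that add atoms: none
Why: Catalytic hydrogenolysis of the two aryl benzyl ethers under neutral conditions should spare the slower-reacting 2-aryltetrahydrofuran C–O bond and sets no stereocentre.

**Compound list**

1 | syringaldehyde (4-hydroxy-3,5-dimethoxybenzaldehyde) | COc1cc(C=O)cc(OC)c1O | starting material
2 | 4-(benzyloxy)-3,5-dimethoxybenzaldehyde | COc1cc(C=O)cc(OC)c1OCc1ccccc1 | intermediate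
3 | propane-1,3-dithiol | SCCCS | starting material
4 | 2-[4-(benzyloxy)-3,5-dimethoxyphenyl]-1,3-dithiane | COc1cc(C2SCCCS2)cc(OC)c1OCc1ccccc1 | intermediate
5 | [4-(benzyloxy)-3,5-dimethoxyphenyl]methanol | COc1cc(CO)cc(OC)c1OCc1ccccc1 | intermediate
6 | 2-(benzyloxy)-5-(bromomethyl)-1,3-dimethoxybenzene | COc1cc(CBr)cc(OC)c1OCc1ccccc1 | intermediate
7 | furfural (furan-2-carbaldehyde) | O=Cc1ccco1 | starting material
8 | 5-hydroxyfuran-2(5H)-one, racemic | O=C1C=CC(O)O1 | intermediate
9 | (1R,2S,5R)-(−)-menthol | CC(C)[C@@H]1CC[C@@H](C)C[C@H]1O | starting material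
10 | 5-{[(1R,2S,5R)-2-isopropyl-5-methylcyclohexyl]oxy}furan-2(5H)-one, mixture of C5 epimers | O=C1C=CC(O[C@@H]2C[C@H](C)CC[C@H]2C(C)C)O1 | intermediate
11 | (5R)-5-{[(1R,2S,5R)-2-isopropyl-5-methylcyclohexyl]oxy}furan-2(5H)-one | O=C1C=C[C@H](O[C@@H]2C[C@H](C)CC[C@H]2C(C)C)O1 | intermediate
12 | {2-[4-(benzyloxy)-3,5-dimethoxyphenyl]-1,3-dithian-2-yl}lithium | [Li]C1(c2cc(OC)c(OCc3ccccc3)c(OC)c2)SCCCS1 | intermediate
13 | lithium (4R,5R)-4-{2-[4-(benzyloxy)-3,5-dimethoxyphenyl]-1,3-dithian-2-yl}-5-{[(1R,2S,5R)-2-isopropyl-5-methylcyclohexyl]oxy}-4,5-dihydrofuran-2-olate | [Li]OC1=C[C@@H](C2(c3cc(OC)c(OCc4ccccc4)c(OC)c3)SCCCS2)[C@H](O[C@@H]2C[C@H](C)CC[C@H]2C(C)C)O1 | intermediate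
14 | (3R,4R,5R)-3-[4-(benzyloxy)-3,5-dimethoxybenzyl]-4-{2-[4-(benzyloxy)-3,5-dimethoxyphenyl]-1,3-dithian-2-yl}-5-{[(1R,2S,5R)-2-isopropyl-5-methylcyclohexyl]oxy}dihydrofuran-2(3H)-one | COc1cc(C[C@H]2C(=O)O[C@@H](O[C@@H]3C[C@H](C)CC[C@H]3C(C)C)[C@@H]2C2(c3cc(OC)c(OCc4ccccc4)c(OC)c3)SCCCS2)cc(OC)c1OCc1ccccc1 | intermediate
15 | (3R,4R,5R)-4-[4-(benzyloxy)-3,5-dimethoxybenzoyl]-3-[4-(benzyloxy)-3,5-dimethoxybenzyl]-5-{[(1R,2S,5R)-2-isopropyl-5-methylcyclohexyl]oxy}dihydrofuran-2(3H)-one | COc1cc(C[C@H]2C(=O)O[C@@H](O[C@@H]3C[C@H](C)CC[C@H]3C(C)C)[C@@H]2C(=O)c2cc(OC)c(OCc3ccccc3)c(OC)c2)cc(OC)c1OCc1ccccc1 | intermediate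
16 | (2R,3R)-2-[4-(benzyloxy)-3,5-dimethoxybenzyl]-3-{[4-(benzyloxy)-3,5-dimethoxyphenyl](hydroxy)methyl}butane-1,4-diol, mixture of carbinol epimers | COc1cc(C[C@@H](CO)[C@H](CO)C(O)c2cc(OC)c(OCc3ccccc3)c(OC)c2)cc(OC)c1OCc1ccccc1 | intermediate
17 | {(2S,3R,4R)-2-[4-(benzyloxy)-3,5-dimethoxyphenyl]-4-[4-(benzyloxy)-3,5-dimethoxybenzyl]tetrahydrofuran-3-yl}methanol | COc1cc(C[C@H]2CO[C@H](c3cc(OC)c(OCc4ccccc4)c(OC)c3)[C@H]2CO)cc(OC)c1OCc1ccccc1 | intermediate
18 | (+)-(7S,8R,8'R)-5,5'-dimethoxylariciresinol, 4-{[(3R,4R,5S)-5-(4-hydroxy-3,5-dimethoxyphenyl)-4-(hydroxymethyl)tetrahydrofuran-3-yl]methyl}-2,6-dimethoxyphenol | COc1cc(C[C@H]2CO[C@H](c3cc(OC)c(O)c(OC)c3)[C@H]2CO)cc(OC)c1O | target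

**Step count**

Total: 11 steps. Longest linear sequence: 8 steps (1 → 2 → 5 → 6 → 14 → 15 → 16 → 17 → 18).

**Steps most likely to fail**

Step 7. The enolate capture may be incomplete. Residual dithianyl anion 12 can consume the bromide directly, or enolate 13 can be protonated before it is alkylated, so that the second C–C bond forms only in part. The fallback sets out from 4 and 11 and separates the two bond formations. The conjugate addition is run alone (n-BuLi, THF, −78 °C; aq. NH4Cl) and the adduct (4R,5R)-4-{2-[4-(benzyloxy)-3,5-dimethoxyphenyl]-1,3-dithian-2-yl}-5-{[(1R,2S,5R)-2-isopropyl-5-methylcyclohexyl]oxy}dihydrofuran-2(3H)-one F1 is purified. It is then deprotonated with LiN(i-Pr)2 in THF–DMPU at −78 °C, which regenerates enolate 13 free of any other nucleophile, and alkylated with 6. This should come back to the route at 14 with the same anti selectivity.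

Step 10. The benzyl-capped syringyl carbinol may ionise only with acid strong enough to let the cation be captured by the electron-rich ring of the neighbouring arylmethyl group (six-membered Friedel–Crafts closure) in competition with capture by oxygen. Equilibration to the 2,3-trans ether may also be slow. The fallback sets out from 16 and reverses the last two operations. The benzyl ethers are removed first (H2, 10% Pd/C, EtOAc, neutral, stopped after two equivalents), which should give (2R,3R)-2-(4-hydroxy-3,5-dimethoxybenzyl)-3-[hydroxy(4-hydroxy-3,5-dimethoxyphenyl)methyl]butane-1,4-diol F2. As a free 4-hydroxybenzylic alcohol, this triol should lose water to a neutral quinone methide under much milder conditions (catalytic pyridinium p-toluenesulfonate, THF, rt). Reversible intramolecular oxa-Michael addition of the C9' hydroxyl then closes the ring trans to the hydroxymethyl group, and the sequence arrives directly at 18. The 2-aryltetrahydrofuran is then never exposed to hydrogenolysis.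

Step 8. The electron-rich rings may be oxidised by the iodine reagent, or the aroyl group, once unveiled next to the acetal carbon, may trigger β-elimination or epimerisation at lactone C4. The fallback sets out from 14 and reduces before unmasking. LiAlH4 in THF leaves the dithiane intact and should give (2R,3R)-2-[4-(benzyloxy)-3,5-dimethoxybenzyl]-3-{2-[4-(benzyloxy)-3,5-dimethoxyphenyl]-1,3-dithian-2-yl}butane-1,4-diol F3. Non-oxidative S-alkylative hydrolysis (MeI, CaCO3, aq. MeCN, 40 °C), assisted by the neighbouring C9' hydroxyl, should then give the cyclic hemiketal (3R,4R)-2-[4-(benzyloxy)-3,5-dimethoxyphenyl]-4-[4-(benzyloxy)-3,5-dimethoxybenzyl]-3-(hydroxymethyl)tetrahydrofuran-2-ol F4, which is in equilibrium with its open hydroxy ketone. NaBH4 in MeOH reduces the open form, and the sequence comes back to the route at 16.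

**Further compounds**

F1 | step 7 | (4R,5R)-4-{2-[4-(benzyloxy)-3,5-dimethoxyphenyl]-1,3-dithian-2-yl}-5-{[(1R,2S,5R)-2-isopropyl-5-methylcyclohexyl]oxy}dihydrofuran-2(3H)-one | O=C1C[C@@H](C2(c3cc(OC)c(OCc4ccccc4)c(OC)c3)SCCCS2)[C@H](O[C@@H]2C[C@H](C)CC[C@H]2C(C)C)O1
F2 | step 10 | (2R,3R)-2-(4-hydroxy-3,5-dimethoxybenzyl)-3-[hydroxy(4-hydroxy-3,5-dimethoxyphenyl)methyl]butane-1,4-diol, mixture of carbinol epimers | COc1cc(C[C@@H](CO)[C@H](CO)C(O)c2cc(OC)c(O)c(OC)c2)cc(OC)c1O
F3 | step 8 | (2R,3R)-2-[4-(benzyloxy)-3,5-dimethoxybenzyl]-3-{2-[4-(benzyloxy)-3,5-dimethoxyphenyl]-1,3-dithian-2-yl}butane-1,4-diol | COc1cc(C[C@@H](CO)[C@H](CO)C2(c3cc(OC)c(OCc4ccccc4)c(OC)c3)SCCCS2)cc(OC)c1OCc1ccccc1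
F4 | step 8 | (3R,4R)-2-[4-(benzyloxy)-3,5-dimethoxyphenyl]-4-[4-(benzyloxy)-3,5-dimethoxybenzyl]-3-(hydroxymethyl)tetrahydrofuran-2-ol, mixture of anomers | COc1cc(C[C@H]2COC(O)(c3cc(OC)c(OCc4ccccc4)c(OC)c3)[C@H]2CO)cc(OC)c1OCc1ccccc1
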